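**Atom labels used throughout:** C1 = CMe2, C2 = CHBr, C3 and C4 = ring CH2CH2, C5 = C(Me)–O, O6 = ring oxygen, C7 = OCH(C12H2Br), C8 = C(C13H2OH)=, C9 = alkene CH, C10 = CH2, C11 = ring-fusion CH. Ring A = C1–C5 and C11; ring B = C5, O6, C7–C11.

## Analysis of the target

The target, [(2R,5aS,7S,9aS)-7-bromo-2-(bromomethyl)-6,6,9a-trimethyl-2,5,5a,6,7,8,9,9a-octahydro-1-benzoxepin-3-yl]methanol, is a cyclohexane (ring A) fused through the C5–C11 bond to a 2,5-dihydrooxepine (ring B). It has four stereocentres. C5 (quaternary, methyl and O6) and C11 are trans-related, so the fusion is trans with the C5 methyl axial. The C2 bromine is equatorial and on the face of that methyl, and at C7 the CH2Br group is cis to the C5 methyl across O6, with H7 on the face of H11. The sensitive groups are the secondary bromide beside the gem-dimethyl carbon (open to elimination and 1,2-methyl shift), the primary bromide β to the ether oxygen, the allylic ether carbon C7, and the allylic primary alcohol on the trisubstituted C8=C9 alkene. The hard points are the fully substituted, oxygen-bearing C5 next to C11, the seven-membered ether, a bromide at a neopentyl position, and C7, which is remote from the stereocentres of ring A. The plan rests on the bonds C5–C11 and C1–C2: they stand 1,4 to each other in ring A and C5/C11 carry trans substituents, which is the pattern of a trans-fused Diels–Alder adduct once C3=C4 is an alkene and C1 carries an activating group. The five atoms O6–C7–C8–C9–C10 then form the tether between diene and dienophile if O6–C7 is an ester, so ring B can arise as an unsaturated seven-membered lactone in the same step.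

## Retrosynthetic reasoning

**31 back to 27.** The C13 hydroxyl is carried as a triisopropylsilyl ether to the last step (31 from 30). A silyl ether has no benzylic C–H, survives Lewis acid, radical, oxidising and hydride conditions, and leaves under conditions that spare both bromides. The C12–Br bond is cut to primary alcohol 29. C7 with its C12 carbon is traced to the lactone carbonyl of 27: methylenation gives enol ether 28 and hydroboration–oxidation gives 29. This turns an sp2 lactone carbon, which a cycloaddition can deliver, into the C7 stereocentre; the forward reaction has to add hydrogen to C7 from the face of H11.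

**27 back to 23.** The C2–Br bond is cut with inversion to axial alcohol 26, this to ketone 25, to enone 24, and finally to the C2 methylene of cyclohexene 23. The cut is made here because the cycloaddition leaves its alkene at C3=C4 and C2 is the only allylic C–H position of that alkene (C5 is quaternary), so the oxidation has one possible site. The price is a substitution at a neopentyl centre.

**23 back to 21.** One methyl group on C1 is traced to a formyl group (23 from tosylhydrazone 22 from aldehyde 21). The dienophile needs an activating group, and a formyl group is the one a chiral boron Lewis acid binds best. It is reduced to methyl before C2 is oxidised, so that no 1,3-dicarbonyl unit arises.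

**21 back to 20 (key disconnection).** Cutting C5–C11 and C1–C2 of 21 opens rings A and B together and leads to the acyclic dienyl ester 20. What is gained is two rings, two skeletal bonds and three stereocentres from a precursor that holds every carbon of the target except C12. The forward reaction has to add the E enal C11=C1 to the diene C2=C3–C4=C5 with the formyl group endo and on one enal face. It requires 20 to have O6 on the outside of the diene (E enol ester), a Z C8=C9 alkene in the tether and an E enal.

**20 back to 18.** The enal is traced through allylic alcohol 19 to the silyl ether of 18. With the enal in place, the aldehyde needed at C9 for the olefination would sit β,γ to it and the C10 methylene would enolise into conjugation. The same methylene, once flanked by enoate and enal, would also not survive the base of the ester-forming step. So C1 stays at the alcohol level until the ester is made.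

**18 back to 11 and 15.** The O6–C7 ester bond is cut to acid 11 (as chloride 16) and potassium dienolate 17. The dienolate is not made by deprotonating an enone, since kinetic deprotonation would take the α′ methyl protons and the enolate geometry would not be controlled. It is released instead from the stereodefined enol acetate 15. 15 is cut at C3–C4 to alkenyl iodide 13 and stannane 14, and 13 comes from alkyne 12 by anti addition of iodine and acetate, which is what places oxygen trans to C3.

**11 back to 9 and 6.** Acid 11 comes from methyl ester 10, and C8=C9 is cut by a Z-selective phosphonate olefination to phosphonate 9 and aldehyde 6. 9 comes from 7 and 8 by C-alkylation, which brings in C13 already silylated. 6 comes from alcohol 5, which is cut at C10–C11 and at the C1–methyl bond: syn methylalumination of alkyne 1 and opening of oxirane 2 by the alkenyl aluminium species 3 and 4.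

## Alternatives that were turned down

**Alternative 1:** The disconnection is O6–C7. Forward, a rhodium carbenoid generated at C7 from diazo keto ester A2 inserts into the O–H bond of the tertiary C5 alcohol and gives bicyclic β-keto ester A1. In its favour, ring A of A2 can come from electrophilic cyclisation chemistry with the C2 bromide already equatorial, so the neopentyl substitution is avoided. Carbenoid O–H insertion is also a proven way to seven-membered ethers and is less sensitive to a tertiary alcohol than an SN2 etherification. Against it, A1 is still far from the target. C7 is a labile β-keto ester centre that has to be set late. The ester has to become CH2Br, and the C8 ketone has to become an sp2 carbon bearing C13 with the alkene toward C9, against the natural enolisation toward C7. The enantiopure ring A precursor also needs an asymmetric halocyclisation for which there is no general catalytic answer. On the C2 bromide and on precedent for the ring closure this alternative is stronger. The chosen strategy offers instead both rings and three stereocentres in one catalyst-controlled step, with C8=C9 and C13 already in place.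

**Alternative 2:** The disconnection is C5–C11 inside ring B. Forward, lactone A4 is enolised and O-silylated, and the [3,3] shift through the lactone-enforced boat contracts the dioxepanone to oxepene acid A3, breaking C9–O and forming C5–C11. In its favour, the vicinal C5/C11 pair, including the quaternary ether carbon, is set by an ordered sigmatropic process from chiral-pool stereocentres, and C7 is present from the start. Against it, A3 has its alkene at C9=C10 and a silyloxy group on C8, so a transposition and a separate introduction of C13 are needed. The carboxyl group on C5 has to be degraded to methyl. Ring A is still open and has to be closed by a Dieckmann-type condensation, after which the same ketone-to-bromide problem at C2 remains. The enolate of A4 is a β-alkoxy ester enolate that can eliminate. In absolute stereocontrol and in early fixing of C7 this alternative is as strong or stronger. The chosen strategy is much shorter after the key step and needs no carbon degradation.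

**Alternative 3:** The disconnection inserts C8 between C7 and C9. Forward, dibromocyclopropanation of the C7=C9 enol ether of trans-fused dihydropyran A6 and opening of the adduct in methanol give bromo-oxepene ketal A5. In its favour, the ring expansion is a known glycal-type process, it puts the alkene at C8=C9 and leaves a vinyl bromide on C8 as a handle for C13, and the C2 bromide is already in place. Against it, the C7 ketal has to be reduced to C7–H with facial control through an allylic oxocarbenium ion that can also react at C9. The vinyl bromide has to be carbonylated or metalated in the presence of two alkyl bromides, and the carbene step needs strong base on a substrate with a secondary bromide. A6 again requires an enantiopure brominated ring A. On the C2 bromide and the C8 handle this alternative is at least as strong. The chosen strategy offers instead a catalytic asymmetric construction of ring A, C13 carried from the first steps, and C7 made from a lactone rather than a ketal.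

Key step: step 11

**Assumption:** the (S)-diphenylprolinol-derived oxazaborolidinium ion is taken, on the accepted pre-transition-state picture (formyl C–H held near the ring oxygen, one enal face covered by an aryl group), to expose the enal face that leads to 21; if the sense proved opposite, the mirror-image catalyst would be used without other change.

## Route

Step 1
Reactants: 1 tert-butyldimethyl(prop-2-yn-1-yloxy)silane; 2 oxirane
Product: 5 (E)-5-[(tert-butyldimethylsilyl)oxy]-4-methylpent-3-en-1-ol, via (E)-alkenyl(dimethyl)alane 3 (not isolated), via lithium butyl(dimethyl)alkenylaluminate 4 (not isolated)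
Conditions: AlMe3, Cp2ZrCl2 (0.25 equiv), CH2Cl2, 0 °C → rt; volatiles removed, hexane/THF; n-BuLi, −78 °C; 2, −78 °C → rt
Reagents that add atoms: trimethylaluminium, C[Al](C)C
Why: Zirconium-catalysed methylalumination (Negishi carboalumination) adds methyl and aluminium syn across the alkyne with aluminium at the terminus; alane 3 is activated as ate complex 4, which opens oxirane at carbon with retention of the alkene geometry, so the new CH2CH2OH chain ends cis to the methyl group (E alkene).

Step 2
Reactants: 5 (E)-5-[(tert-butyldimethylsilyl)oxy]-4-methylpent-3-en-1-ol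
Product: 6 (E)-5-[(tert-butyldimethylsilyl)oxy]-4-methylpent-3-enal
Conditions: Dess–Martin periodinane, NaHCO3, CH2Cl2, 0 °C; used at once
Reagents that add atoms: none
Why: Dess–Martin oxidation of the primary homoallylic alcohol under bicarbonate buffering stops at the aldehyde and avoids the acid or base that would move the β,γ-alkene into conjugation.

Step 3
Reactants: 7 methyl bis(2,2,2-trifluoroethyl)phosphonoacetate; 8 (chloromethoxy)triisopropylsilane
Product: 9 methyl 2-[bis(2,2,2-trifluoroethoxy)phosphoryl]-3-[(triisopropylsilyl)oxy]propanoate (racemic)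
Conditions: NaH, THF, 0 °C; then 8, 0 °C → rt
Reagents that add atoms: none
Why: C-alkylation of the sodium salt of the stabilised phosphonoacetate by a reactive α-chloro ether (SN2) brings in C13 with its oxygen already silylated; the new stereocentre is lost in step 4.

Step 4
Reactants: 9 methyl 2-[bis(2,2,2-trifluoroethoxy)phosphoryl]-3-[(triisopropylsilyl)oxy]propanoate; 6 (E)-5-[(tert-butyldimethylsilyl)oxy]-4-methylpent-3-enal
Product: 10 methyl (2Z,5E)-7-[(tert-butyldimethylsilyl)oxy]-6-methyl-2-{[(triisopropylsilyl)oxy]methyl}hepta-2,5-dienoate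
Conditions: KN(SiMe3)2, 18-crown-6, THF, −78 °C; then 6, −78 °C
Reagents that add atoms: none
Why: Still–Gennari olefination: the electron-poor bis(trifluoroethyl) phosphonate eliminates fast from the kinetically formed adduct under dissociating conditions, which gives the Z trisubstituted enoate with the ester cis to C10; the low temperature keeps the β,γ-unsaturated aldehyde from isomerising.

Step 5
Reactants: 10 methyl (2Z,5E)-7-[(tert-butyldimethylsilyl)oxy]-6-methyl-2-{[(triisopropylsilyl)oxy]methyl}hepta-2,5-dienoate
Product: 11 (2Z,5E)-7-[(tert-butyldimethylsilyl)oxy]-6-methyl-2-{[(triisopropylsilyl)oxy]methyl}hepta-2,5-dienoic acid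
Conditions: LiOH, THF/MeOH/H2O, rt → 40 °C; then 0.5 M HCl to pH 4, 0 °C
Reagents that add atoms: lithium hydroxide, [Li+].[OH-]
Why: Saponification of the methyl ester; both silyl ethers and both alkene geometries are stable to hydroxide, and the acid is freed at mildly acidic pH.

Step 6
Reactants: 12 propyne
Product: 13 (E)-1-iodoprop-1-en-2-yl acetate
Conditions: IPy2BF4, HBF4·OEt2, AcOH/CH2Cl2, −40 → 0 °C
Reagents that add atoms: bis(pyridine)iodonium tetrafluoroborate, F[B-](F)(F)F.c1cc[n+](cc1)[I-][n+]1ccccc1; acetic acid, CC(=O)O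
Why: Anti iodoacetoxylation of a terminal alkyne: the iodonium ion is opened by acetate at the internal carbon from the face opposite to iodine, which puts oxygen and iodine trans (E) and the methyl group on the oxygen-bearing carbon.

Step 7
Reactants: 13 (E)-1-iodoprop-1-en-2-yl acetate; 14 tributyl(vinyl)stannane
Product: 15 (2E)-penta-2,4-dien-2-yl acetate
Conditions: Pd2(dba)3 (2.5 mol %), AsPh3 (10 mol %), CuI (10 mol %), NMP, rt
Reagents that add atoms: none
Why: Stille coupling of the alkenyl iodide proceeds with retention at the iodide carbon under neutral conditions that the enol acetate tolerates, so oxygen ends trans to the vinyl group.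

Step 8
Reactants: 11 (2Z,5E)-7-[(tert-butyldimethylsilyl)oxy]-6-methyl-2-{[(triisopropylsilyl)oxy]methyl}hepta-2,5-dienoic acid; 15 (2E)-penta-2,4-dien-2-yl acetate
Product: 18 (2E)-penta-2,4-dien-2-yl (2Z,5E)-7-[(tert-butyldimethylsilyl)oxy]-6-methyl-2-{[(triisopropylsilyl)oxy]methyl}hepta-2,5-dienoate, via dienoyl chloride 16 (not isolated), via potassium (E)-penta-2,4-dien-2-olate 17 (not isolated)
Conditions: 11, 1-chloro-N,N,2-trimethylprop-1-en-1-amine, CH2Cl2, 0 °C; separately 15, KOt-Bu, THF, −78 °C; acid chloride solution added, −78 → −40 °C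
Reagents that add atoms: none
Why: The acid becomes chloride 16 under neutral conditions; tert-butoxide cleaves enol acetate 15 to dienolate 17 with retention of the enolate geometry, and this potassium enolate is acylated on oxygen by 16 at low temperature (enolate O-acylation), so the E geometry of the dienyl ester is inherited from 15.

Step 9
Reactants: 18 (2E)-penta-2,4-dien-2-yl (2Z,5E)-7-[(tert-butyldimethylsilyl)oxy]-6-methyl-2-{[(triisopropylsilyl)oxy]methyl}hepta-2,5-dienoate
Product: 19 (2E)-penta-2,4-dien-2-yl (2Z,5E)-7-hydroxy-6-methyl-2-{[(triisopropylsilyl)oxy]methyl}hepta-2,5-dienoate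
Conditions: HF·pyridine, pyridine, THF, 0 °C
Reagents that add atoms: none
Why: Buffered fluoride desilylation removes the primary tert-butyldimethylsilyl ether much faster than the triisopropylsilyl ether and leaves the enol ester alone.

Step 10
Reactants: 19 (2E)-penta-2,4-dien-2-yl (2Z,5E)-7-hydroxy-6-methyl-2-{[(triisopropylsilyl)oxy]methyl}hepta-2,5-dienoate
Product: 20 (2E)-penta-2,4-dien-2-yl (2Z,5E)-6-methyl-7-oxo-2-{[(triisopropylsilyl)oxy]methyl}hepta-2,5-dienoate
Conditions: MnO2, CH2Cl2, rt
Reagents that add atoms: none
Why: MnO2 oxidises the primary allylic alcohol to the E enal under neutral, heterogeneous conditions, so the acidic C10 methylene between the two electron-poor alkenes is not disturbed.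

Step 11
Reactants: 20 (2E)-penta-2,4-dien-2-yl (2Z,5E)-6-methyl-7-oxo-2-{[(triisopropylsilyl)oxy]methyl}hepta-2,5-dienoate
Product: 21 (5aS,6R,9aS)-6,9a-dimethyl-2-oxo-3-{[(triisopropylsilyl)oxy]methyl}-2,5,5a,6,7,9a-hexahydro-1-benzoxepine-6-carbaldehyde
Conditions: (S)-o-tolyl-CBS oxazaborolidine (20 mol %), Tf2NH (18 mol %), CH2Cl2 (0.02 M), −40 °C → rt; Et3N quench at low temperature
Reagents that add atoms: none
Why: Proposed new method: the protonated oxazaborolidine binds the formyl oxygen of 20 and lowers the LUMO of the C11=C1 enal, which adds suprafacially to the s-cis C2=C3–C4=C5 diene in a concerted, asynchronous [4+2] step; the closest known reaction types are type 1 intramolecular Diels–Alder reactions of ester-tethered trienes that give trans-fused bicycles and oxazaborolidinium-catalysed Diels–Alder reactions of 2-methyl-2-enals, but a dienyl-ester tether closing a seven-membered lactone has not been shown. Ring A closes as the cyclohexene by the two new bonds C5–C11 and C1–C2. Ring B closes at the same moment as the seven-membered unsaturated lactone, in the fused mode, because the five-atom tether O6–C7–C8–C9–C10 already joins the diene terminus C5 to the dienophile carbon C11 and its Z C8=C9 alkene folds the chain. C5 is set by the diene geometry (O6 outside, methyl inside), C11 by the tether lying exo, which is the same as the formyl group lying endo under the Lewis acid, and C1 by the E geometry of the enal, so O6, H11 and the formyl group end on one face and the fusion is trans. The absolute configuration comes from the catalyst, which leaves one face of the coordinated s-trans enal open. The step needs formyl-endo over formyl-exo selectivity and one enal face, while the regiochemistry is fixed by the short tether against the polarity of a 1-acyloxy diene. That mismatch, the inside methyl and the need for the less favoured ester rotamer are the reasons why warming may be needed.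

Step 12
Reactants: 21 (5aS,6R,9aS)-6,9a-dimethyl-2-oxo-3-{[(triisopropylsilyl)oxy]methyl}-2,5,5a,6,7,9a-hexahydro-1-benzoxepine-6-carbaldehyde
Product: 22 N'-{(E)-[(5aS,6R,9aS)-6,9a-dimethyl-2-oxo-3-{[(triisopropylsilyl)oxy]methyl}-2,5,5a,6,7,9a-hexahydro-1-benzoxepin-6-yl]methylidene}-4-methylbenzenesulfonohydrazide
Conditions: TsNHNH2, EtOH, rt
Reagents that add atoms: 4-methylbenzenesulfonohydrazide, Cc1ccc(cc1)S(=O)(=O)NN
Why: Condensation of the neopentyl aldehyde with the sulfonyl hydrazide gives the hydrazone; lactone and silyl ether do not react.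

Step 13
Reactants: 22 N'-{(E)-[(5aS,6R,9aS)-6,9a-dimethyl-2-oxo-3-{[(triisopropylsilyl)oxy]methyl}-2,5,5a,6,7,9a-hexahydro-1-benzoxepin-6-yl]methylidene}-4-methylbenzenesulfonohydrazide
Product: 23 (5aS,9aS)-6,6,9a-trimethyl-3-{[(triisopropylsilyl)oxy]methyl}-5,5a,6,7-tetrahydro-1-benzoxepin-2(9aH)-one
Conditions: catecholborane, CHCl3, 0 °C → rt; then NaOAc·3H2O, reflux
Reagents that add atoms: none
Why: Kabalka-type reduction of the tosylhydrazone: the borane adds hydride to C=N, acetate induces loss of sulfinate and the diazene loses N2 to leave a methyl group, which makes C1 the gem-dimethyl carbon and removes its stereocentre.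

Step 14
Reactants: 23 (5aS,9aS)-6,6,9a-trimethyl-3-{[(triisopropylsilyl)oxy]methyl}-5,5a,6,7-tetrahydro-1-benzoxepin-2(9aH)-one
Product: 24 (5aS,9aS)-6,6,9a-trimethyl-3-{[(triisopropylsilyl)oxy]methyl}-5a,6-dihydro-1-benzoxepine-2,7(5H,9aH)-dione
Conditions: Rh2(cap)4 (cap = caprolactamate, 1 mol %), t-BuOOH, K2CO3 (0.5 equiv), CH2Cl2, rt
Reagents that add atoms: tert-butyl hydroperoxide, CC(C)(C)OO
Why: Dirhodium-catalysed allylic oxidation abstracts hydrogen at C2, the only allylic C–H position of the ring A alkene, and takes it to the enone; the electron-poor C8=C9 alkene activates its neighbouring C–H bonds less.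

Step 15
Reactants: 24 (5aS,9aS)-6,6,9a-trimethyl-3-{[(triisopropylsilyl)oxy]methyl}-5a,6-dihydro-1-benzoxepine-2,7(5H,9aH)-dione
Product: 25 (5aS,9aS)-6,6,9a-trimethyl-3-{[(triisopropylsilyl)oxy]methyl}-5a,6,8,9-tetrahydro-1-benzoxepine-2,7(5H,9aH)-dione
Conditions: H2 (1 atm), RhCl(PPh3)3 (10 mol %), benzene, rt
Reagents that add atoms: none
Why: Homogeneous hydrogenation with RhCl(PPh3)3 reduces the disubstituted enone alkene and leaves the trisubstituted, conjugated C8=C9 alkene, as in the selective 1,2-reduction of steroidal 1,4-dien-3-ones.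

Step 16
Reactants: 25 (5aS,9aS)-6,6,9a-trimethyl-3-{[(triisopropylsilyl)oxy]methyl}-5a,6,8,9-tetrahydro-1-benzoxepine-2,7(5H,9aH)-dione
Product: 26 (5aS,7R,9aS)-7-hydroxy-6,6,9a-trimethyl-3-{[(triisopropylsilyl)oxy]methyl}-5,5a,6,7,8,9-hexahydro-1-benzoxepin-2(9aH)-one
Conditions: LiBH(s-Bu)3, THF, −78 °C; then H2O
Reagents that add atoms: none
Why: The bulky trialkylborohydride attacks the C2 carbonyl along the equatorial line, as with 4,4-dimethyl-3-oxo steroids and triterpenoids, and gives the axial alcohol; the hindered unsaturated lactone should not be reduced at this temperature.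

Step 17
Reactants: 26 (5aS,7R,9aS)-7-hydroxy-6,6,9a-trimethyl-3-{[(triisopropylsilyl)oxy]methyl}-5,5a,6,7,8,9-hexahydro-1-benzoxepin-2(9aH)-one
Product: 27 (5aS,7S,9aS)-7-bromo-6,6,9a-trimethyl-3-{[(triisopropylsilyl)oxy]methyl}-5,5a,6,7,8,9-hexahydro-1-benzoxepin-2(9aH)-one
Conditions: CBr4, PPh3, toluene, 0 → 60 °C
Reagents that add atoms: carbon tetrabromide, BrC(Br)(Br)Br
Why: Appel bromination: bromide displaces the alkoxyphosphonium group with inversion (SN2), which turns the axial alcohol into the equatorial bromide of the target; the reaction type is known for axial alcohols beside a gem-dimethyl carbon, though elimination competes.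

Step 18
Reactants: 27 (5aS,7S,9aS)-7-bromo-6,6,9a-trimethyl-3-{[(triisopropylsilyl)oxy]methyl}-5,5a,6,7,8,9-hexahydro-1-benzoxepin-2(9aH)-one
Product: 28 {[(5aS,7S,9aS)-7-bromo-6,6,9a-trimethyl-2-methylidene-2,5,5a,6,7,8,9,9a-octahydro-1-benzoxepin-3-yl]methoxy}triisopropylsilane
Conditions: Cp2TiMe2 (3 equiv), toluene, 70 °C, dark; filtered through basic alumina
Reagents that add atoms: dimethyltitanocene, [CH3-].[CH3-].[Ti+4].c1cc[cH-]c1.c1cc[cH-]c1
Why: Petasis methylenation: the titanium methylidene formed on heating converts the lactone carbonyl into the exocyclic enol ether through an oxatitanacyclobutane; alkyl bromide and silyl ether are tolerated.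

Step 19
Reactants: 28 {[(5aS,7S,9aS)-7-bromo-6,6,9a-trimethyl-2-methylidene-2,5,5a,6,7,8,9,9a-octahydro-1-benzoxepin-3-yl]methoxy}triisopropylsilane
Product: 29 [(2R,5aS,7S,9aS)-7-bromo-6,6,9a-trimethyl-3-{[(triisopropylsilyl)oxy]methyl}-2,5,5a,6,7,8,9,9a-octahydro-1-benzoxepin-2-yl]methanol
Conditions: 9-BBN, THF, 0 °C → rt; then H2O2, aq. NaOAc, 0 °C
Reagents that add atoms: hydrogen peroxide, OO
Why: Hydroboration–oxidation: the hindered borane adds boron to the terminal C12 of the enol ether and hydrogen to C7 from the face opposite to the axial C5 methyl, which is 1,3 to C7 across O6; this sets C7 with the CH2OH group cis to that methyl, and buffered peroxide then gives the primary alcohol.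

Step 20
Reactants: 29 [(2R,5aS,7S,9aS)-7-bromo-6,6,9a-trimethyl-3-{[(triisopropylsilyl)oxy]methyl}-2,5,5a,6,7,8,9,9a-octahydro-1-benzoxepin-2-yl]methanol
Product: 30 {[(2R,5aS,7S,9aS)-7-bromo-2-(bromomethyl)-6,6,9a-trimethyl-2,5,5a,6,7,8,9,9a-octahydro-1-benzoxepin-3-yl]methoxy}triisopropylsilane
Conditions: CBr4, PPh3, CH2Cl2, 0 °C
Reagents that add atoms: carbon tetrabromide, BrC(Br)(Br)Br
Why: Appel bromination of the unhindered primary alcohol (SN2); the secondary bromide and the silyl ether are inert.

Step 21
Reactants: 30 {[(2R,5aS,7S,9aS)-7-bromo-2-(bromomethyl)-6,6,9a-trimethyl-2,5,5a,6,7,8,9,9a-octahydro-1-benzoxepin-3-yl]methoxy}triisopropylsilane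
Product: 31 [(2R,5aS,7S,9aS)-7-bromo-2-(bromomethyl)-6,6,9a-trimethyl-2,5,5a,6,7,8,9,9a-octahydro-1-benzoxepin-3-yl]methanol
Conditions: HF·pyridine, THF, 0 °C → rt
Reagents that add atoms: none
Why: Fluoride cleavage of the primary silyl ether under acidic, non-basic conditions frees the allylic alcohol without elimination of the β-alkoxy bromide and gives the target.

## Compound list

1 | tert-butyldimethyl(prop-2-yn-1-yloxy)silane | C#CCO[Si](C)(C)C(C)(C)C | starting material
2 | oxirane | C1CO1 | starting material
3 | dimethyl[(1E)-3-[(tert-butyldimethylsilyl)oxy]-2-methylprop-1-en-1-yl]alane | C[Al](C)/C=C(\C)CO[Si](C)(C)C(C)(C)C | intermediate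
4 | lithium butyl[(1E)-3-[(tert-butyldimethylsilyl)oxy]-2-methylprop-1-en-1-yl]dimethylaluminate | [Li+].CCCC[Al-](C)(C)/C=C(\C)CO[Si](C)(C)C(C)(C)C | intermediate
5 | (E)-5-[(tert-butyldimethylsilyl)oxy]-4-methylpent-3-en-1-ol | OCC/C=C(\C)CO[Si](C)(C)C(C)(C)C | intermediate
6 | (E)-5-[(tert-butyldimethylsilyl)oxy]-4-methylpent-3-enal | O=CC/C=C(\C)CO[Si](C)(C)C(C)(C)C | intermediate
7 | methyl bis(2,2,2-trifluoroethyl)phosphonoacetate | COC(=O)CP(=O)(OCC(F)(F)F)OCC(F)(F)F | starting material
8 | (chloromethoxy)triisopropylsilane | ClCO[Si](C(C)C)(C(C)C)C(C)C | starting material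
9 | methyl 2-[bis(2,2,2-trifluoroethoxy)phosphoryl]-3-[(triisopropylsilyl)oxy]propanoate (racemic) | COC(=O)C(CO[Si](C(C)C)(C(C)C)C(C)C)P(=O)(OCC(F)(F)F)OCC(F)(F)F | intermediate
10 | methyl (2Z,5E)-7-[(tert-butyldimethylsilyl)oxy]-6-methyl-2-{[(triisopropylsilyl)oxy]methyl}hepta-2,5-dienoate | COC(=O)/C(CO[Si](C(C)C)(C(C)C)C(C)C)=C\C/C=C(\C)CO[Si](C)(C)C(C)(C)C | intermediate
11 | (2Z,5E)-7-[(tert-butyldimethylsilyl)oxy]-6-methyl-2-{[(triisopropylsilyl)oxy]methyl}hepta-2,5-dienoic acid | OC(=O)/C(CO[Si](C(C)C)(C(C)C)C(C)C)=C\C/C=C(\C)CO[Si](C)(C)C(C)(C)C | intermediate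
12 | propyne | CC#C | starting material
13 | (E)-1-iodoprop-1-en-2-yl acetate (O and I trans) | CC(=O)O/C(C)=C/I | intermediate
14 | tributyl(vinyl)stannane | C=C[Sn](CCCC)(CCCC)CCCC | starting material
15 | (2E)-penta-2,4-dien-2-yl acetate (O trans to the vinyl group) | CC(=O)O/C(C)=C/C=C | intermediate
16 | (2Z,5E)-7-[(tert-butyldimethylsilyl)oxy]-6-methyl-2-{[(triisopropylsilyl)oxy]methyl}hepta-2,5-dienoyl chloride | ClC(=O)/C(CO[Si](C(C)C)(C(C)C)C(C)C)=C\C/C=C(\C)CO[Si](C)(C)C(C)(C)C | intermediate
17 | potassium (E)-penta-2,4-dien-2-olate | [K+].[O-]/C(C)=C/C=C | intermediate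
18 | (2E)-penta-2,4-dien-2-yl (2Z,5E)-7-[(tert-butyldimethylsilyl)oxy]-6-methyl-2-{[(triisopropylsilyl)oxy]methyl}hepta-2,5-dienoate | C=C/C=C(\C)OC(=O)/C(CO[Si](C(C)C)(C(C)C)C(C)C)=C\C/C=C(\C)CO[Si](C)(C)C(C)(C)C | intermediate
19 | (2E)-penta-2,4-dien-2-yl (2Z,5E)-7-hydroxy-6-methyl-2-{[(triisopropylsilyl)oxy]methyl}hepta-2,5-dienoate | C=C/C=C(\C)OC(=O)/C(CO[Si](C(C)C)(C(C)C)C(C)C)=C\C/C=C(\C)CO | intermediate
20 | (2E)-penta-2,4-dien-2-yl (2Z,5E)-6-methyl-7-oxo-2-{[(triisopropylsilyl)oxy]methyl}hepta-2,5-dienoate | C=C/C=C(\C)OC(=O)/C(CO[Si](C(C)C)(C(C)C)C(C)C)=C\C/C=C(\C)C=O | intermediate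
21 | (5aS,6R,9aS)-6,9a-dimethyl-2-oxo-3-{[(triisopropylsilyl)oxy]methyl}-2,5,5a,6,7,9a-hexahydro-1-benzoxepine-6-carbaldehyde (trans-fused; formyl, H5a and O1 on one face) | C[C@@]1(C=O)CC=C[C@]2(C)OC(=O)C(CO[Si](C(C)C)(C(C)C)C(C)C)=CC[C@@H]12 | intermediate
22 | N'-{(E)-[(5aS,6R,9aS)-6,9a-dimethyl-2-oxo-3-{[(triisopropylsilyl)oxy]methyl}-2,5,5a,6,7,9a-hexahydro-1-benzoxepin-6-yl]methylidene}-4-methylbenzenesulfonohydrazide | C[C@@]1(/C=N/NS(=O)(=O)c3ccc(C)cc3)CC=C[C@]2(C)OC(=O)C(CO[Si](C(C)C)(C(C)C)C(C)C)=CC[C@@H]12 | intermediate
23 | (5aS,9aS)-6,6,9a-trimethyl-3-{[(triisopropylsilyl)oxy]methyl}-5,5a,6,7-tetrahydro-1-benzoxepin-2(9aH)-one | CC1(C)CC=C[C@]2(C)OC(=O)C(CO[Si](C(C)C)(C(C)C)C(C)C)=CC[C@@H]12 | intermediate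
24 | (5aS,9aS)-6,6,9a-trimethyl-3-{[(triisopropylsilyl)oxy]methyl}-5a,6-dihydro-1-benzoxepine-2,7(5H,9aH)-dione | CC1(C)C(=O)C=C[C@]2(C)OC(=O)C(CO[Si](C(C)C)(C(C)C)C(C)C)=CC[C@@H]12 | intermediate
25 | (5aS,9aS)-6,6,9a-trimethyl-3-{[(triisopropylsilyl)oxy]methyl}-5a,6,8,9-tetrahydro-1-benzoxepine-2,7(5H,9aH)-dione | CC1(C)C(=O)CC[C@]2(C)OC(=O)C(CO[Si](C(C)C)(C(C)C)C(C)C)=CC[C@@H]12 | intermediate
26 | (5aS,7R,9aS)-7-hydroxy-6,6,9a-trimethyl-3-{[(triisopropylsilyl)oxy]methyl}-5,5a,6,7,8,9-hexahydro-1-benzoxepin-2(9aH)-one (axial hydroxyl) | CC1(C)[C@H](O)CC[C@]2(C)OC(=O)C(CO[Si](C(C)C)(C(C)C)C(C)C)=CC[C@@H]12 | intermediate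
27 | (5aS,7S,9aS)-7-bromo-6,6,9a-trimethyl-3-{[(triisopropylsilyl)oxy]methyl}-5,5a,6,7,8,9-hexahydro-1-benzoxepin-2(9aH)-one (equatorial bromide) | CC1(C)[C@@H](Br)CC[C@]2(C)OC(=O)C(CO[Si](C(C)C)(C(C)C)C(C)C)=CC[C@@H]12 | intermediate
28 | {[(5aS,7S,9aS)-7-bromo-6,6,9a-trimethyl-2-methylidene-2,5,5a,6,7,8,9,9a-octahydro-1-benzoxepin-3-yl]methoxy}triisopropylsilane | CC1(C)[C@@H](Br)CC[C@]2(C)OC(=C)C(CO[Si](C(C)C)(C(C)C)C(C)C)=CC[C@@H]12 | intermediate
29 | [(2R,5aS,7S,9aS)-7-bromo-6,6,9a-trimethyl-3-{[(triisopropylsilyl)oxy]methyl}-2,5,5a,6,7,8,9,9a-octahydro-1-benzoxepin-2-yl]methanol | CC1(C)[C@@H](Br)CC[C@]2(C)O[C@@H](CO)C(CO[Si](C(C)C)(C(C)C)C(C)C)=CC[C@@H]12 | intermediate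
30 | {[(2R,5aS,7S,9aS)-7-bromo-2-(bromomethyl)-6,6,9a-trimethyl-2,5,5a,6,7,8,9,9a-octahydro-1-benzoxepin-3-yl]methoxy}triisopropylsilane | CC1(C)[C@@H](Br)CC[C@]2(C)O[C@@H](CBr)C(CO[Si](C(C)C)(C(C)C)C(C)C)=CC[C@@H]12 | intermediate
31 | [(2R,5aS,7S,9aS)-7-bromo-2-(bromomethyl)-6,6,9a-trimethyl-2,5,5a,6,7,8,9,9a-octahydro-1-benzoxepin-3-yl]methanol | CC1(C)[C@@H](Br)CC[C@]2(C)O[C@@H](CBr)C(CO)=CC[C@@H]12 | target

## Step count and least certain steps

Total step count: 21. Longest linear sequence: 18 steps (steps 1, 2, 4, 5 and 8–21, starting from 1).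

**Step 11 (key step).** The most likely failure is that no cycloaddition occurs at temperatures the catalyst tolerates, or that cyclisation goes through an uncatalysed pathway with loss of facial and endo/exo control. The tether forces the acyloxy-bearing terminus C5 onto the enal β-carbon C11 against the polarity of both partners, the inside methyl destabilises the s-cis diene, and the enol ester has to leave its preferred rotamer. Ionisation of the newly formed tertiary allylic C5–O6 bond by the Lewis acid is a second risk.

Fallback by known chemistry, setting out from phosphonate 9 and returning at ketone 25: ring A is made first by an epoxide-initiated cation–olefin cyclisation and ring B is closed afterwards by olefination and lactonisation.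
- Commercial (E)-homogeranic acid is epoxidised at its terminal alkene by Shi epoxidation (fructose-derived ketone of the hand that gives the S epoxide, KHSO5, buffered) to (3E)-6-[(2S)-3,3-dimethyloxiran-2-yl]-4-methylhex-3-enoic acid F1.
- SnCl4 in CH2Cl2 at −78 °C opens the epoxide; the C5=C11 alkene attacks C1 through a chair and the carboxyl group traps C5 anti, which gives the trans-fused hydroxy γ-lactone F2 with C5 and C11 as in 25 and the C2 hydroxyl equatorial.
- i-Bu2AlH reduces F2 to lactol F3, whose open hydroxy-aldehyde form is olefinated with the potassium anion of 9 (KN(SiMe3)2, 18-crown-6) to the Z-enoate diol F4.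
- Dess–Martin oxidation of the secondary alcohol gives keto ester F5, LiOH gives seco acid F6, and Yamaguchi lactonisation onto the tertiary C5 hydroxyl closes ring B and gives 25, so that steps 12–15 are not needed.

**Step 17.** The most likely failure is elimination to the C2=C3 alkene or a 1,2-methyl shift from C1 in place of substitution. Bromide has to pass the axial C1 methyl of a neopentyl centre, while the axial hydrogen on C3 and that methyl are antiperiplanar to the leaving group. Step 16, which feeds it, may in addition give some equatorial alcohol. Fallback, from 25 back to 27: the C–Br bond is made from the ketone by a radical reduction instead of a substitution. 25 is condensed with 1,2-bis(tert-butyldimethylsilyl)hydrazine under Sc(OTf)3 catalysis to the N-silyl hydrazone F7. CuBr2 and Et3N in MeOH convert it to the gem-dibromide F8. One equivalent of Bu3SnH with Et3B and air removes one bromine; the α-bromo radical takes hydrogen along the unhindered axial line and leaves the bromine equatorial, as in 27.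

**Step 14.** The most likely failure is hydrogen abstraction at C10 or C13, both allylic to C8=C9, in competition with the neopentyl C2 methylene, or over-oxidation, because the peroxyl radical chain is only moderately selective. Fallback, from 23 back to 24: an ene-type hydroxylation followed by alcohol oxidation. SeO2 (catalytic) with t-BuOOH attacks only the electron-rich C3=C4 alkene and, after the [2,3] shift, gives the C2 allylic alcohol F9. Dess–Martin periodinane then gives 24.

**Step 19.** The most likely failure is poor facial selectivity at C7, hydroboration reaching the conjugated C8=C9 bond, or hydrolysis of the acid-labile alkoxydiene 28 before it reacts. Fallback, from 27 back to 30: C12 is added to the lactone as a nucleophile and C7 is set by an ionic reduction. LiCH2Br (from CH2Br2 and n-BuLi, −78 °C) adds to the lactone carbonyl to give the bromomethyl lactol F10, which is in equilibrium with its open hydroxy ketone. Et3SiH with TMSOTf then reduces the derived oxocarbenium ion from the face opposite to the C5 methyl. This gives 30 directly, without 28 and 29.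

**Step 8.** The most likely failure is C-acylation of the ambident dienolate at C4 or C2, or vinylketene formation from the acid chloride, in place of O-acylation. Fallback, from 11 (with 13) back to 18: the ester bond is made on a simple enolate and the diene is completed afterwards. KOt-Bu cleaves 13 to potassium (E)-1-iodoprop-1-en-2-olate F11, which is O-acylated by chloride 16 (made from 11 as in step 8) to the iodoenol ester F12. Stille coupling of F12 with 14 (Pd2(dba)3, AsPh3, CuI) installs the vinyl group with retention and gives 18.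

## Further compounds

F1 | step 11 | (3E)-6-[(2S)-3,3-dimethyloxiran-2-yl]-4-methylhex-3-enoic acid | OC(=O)C/C=C(\C)CC[C@@H]1OC1(C)C
F2 | step 11 | (3aS,5S,7aS)-5-hydroxy-4,4,7a-trimethylhexahydro-1-benzofuran-2(3H)-one | CC1(C)[C@@H](O)CC[C@]2(C)OC(=O)C[C@@H]12
F3 | step 11 | (3aS,5S,7aS)-4,4,7a-trimethyloctahydro-1-benzofuran-2,5-diol (lactol, both anomers) | CC1(C)[C@@H](O)CC[C@]2(C)OC(O)C[C@@H]12
F4 | step 11 | methyl (2Z)-4-[(1S,3S,6S)-3,6-dihydroxy-2,2,6-trimethylcyclohexyl]-2-{[(triisopropylsilyl)oxy]methyl}but-2-enoate | COC(=O)/C(CO[Si](C(C)C)(C(C)C)C(C)C)=C\C[C@H]1C(C)(C)[C@@H](O)CC[C@]1(C)O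
F5 | step 11 | methyl (2Z)-4-[(1S,6S)-6-hydroxy-2,2,6-trimethyl-3-oxocyclohexyl]-2-{[(triisopropylsilyl)oxy]methyl}but-2-enoate | COC(=O)/C(CO[Si](C(C)C)(C(C)C)C(C)C)=C\C[C@H]1C(C)(C)C(=O)CC[C@]1(C)O
F6 | step 11 | (2Z)-4-[(1S,6S)-6-hydroxy-2,2,6-trimethyl-3-oxocyclohexyl]-2-{[(triisopropylsilyl)oxy]methyl}but-2-enoic acid | OC(=O)/C(CO[Si](C(C)C)(C(C)C)C(C)C)=C\C[C@H]1C(C)(C)C(=O)CC[C@]1(C)O
F7 | step 17 | (5aS,9aS)-7-{2-[tert-butyl(dimethyl)silyl]hydrazinylidene}-6,6,9a-trimethyl-3-{[(triisopropylsilyl)oxy]methyl}-5,5a,6,7,8,9-hexahydro-1-benzoxepin-2(9aH)-one | CC1(C)C(=NN[Si](C)(C)C(C)(C)C)CC[C@]2(C)OC(=O)C(CO[Si](C(C)C)(C(C)C)C(C)C)=CC[C@@H]12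
F8 | step 17 | (5aS,9aS)-7,7-dibromo-6,6,9a-trimethyl-3-{[(triisopropylsilyl)oxy]methyl}-5,5a,6,7,8,9-hexahydro-1-benzoxepin-2(9aH)-one | CC1(C)C(Br)(Br)CC[C@]2(C)OC(=O)C(CO[Si](C(C)C)(C(C)C)C(C)C)=CC[C@@H]12
F9 | step 14 | (5aS,7R,9aS)-7-hydroxy-6,6,9a-trimethyl-3-{[(triisopropylsilyl)oxy]methyl}-5,5a,6,7-tetrahydro-1-benzoxepin-2(9aH)-one (expected epimer; the centre is lost on oxidation) | CC1(C)[C@H](O)C=C[C@]2(C)OC(=O)C(CO[Si](C(C)C)(C(C)C)C(C)C)=CC[C@@H]12
F10 | step 19 | (5aS,7S,9aS)-7-bromo-2-(bromomethyl)-6,6,9a-trimethyl-3-{[(triisopropylsilyl)oxy]methyl}-2,5,5a,6,7,8,9,9a-octahydro-1-benzoxepin-2-ol (both anomers) | CC1(C)[C@@H](Br)CC[C@]2(C)OC(O)(CBr)C(CO[Si](C(C)C)(C(C)C)C(C)C)=CC[C@@H]12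
F11 | step 8 | potassium (E)-1-iodoprop-1-en-2-olate | [K+].[O-]/C(C)=C/I
F12 | step 8 | (E)-1-iodoprop-1-en-2-yl (2Z,5E)-7-[(tert-butyldimethylsilyl)oxy]-6-methyl-2-{[(triisopropylsilyl)oxy]methyl}hepta-2,5-dienoate | I/C=C(\C)OC(=O)/C(CO[Si](C(C)C)(C(C)C)C(C)C)=C\C/C=C(\C)CO[Si](C)(C)C(C)(C)C
A1 | alternative 1 | ethyl (5aS,7S,9aS)-7-bromo-3-hydroxy-6,6,9a-trimethyl-4,5,5a,6,7,8,9,9a-octahydro-1-benzoxepine-2-carboxylate (enol form of the 3-oxo-oxepane-2-carboxylate) | CC1(C)[C@@H](Br)CC[C@]2(C)OC(C(=O)OCC)=C(O)CC[C@@H]12
A2 | alternative 1 | ethyl 5-[(1S,3S,6S)-3-bromo-6-hydroxy-2,2,6-trimethylcyclohexyl]-2-diazo-3-oxopentanoate | CC1(C)[C@@H](Br)CC[C@](C)(O)[C@H]1CCC(=O)C(=[N+]=[N-])C(=O)OCC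
A3 | alternative 2 | 6-[(tert-butyldimethylsilyl)oxy]-3-(1-methoxy-2-methyl-1-oxopropan-2-yl)-2-(3-methoxy-3-oxopropyl)-7-{[(4-methoxybenzyl)oxy]methyl}-2,3,6,7-tetrahydrooxepine-2-carboxylic acid (C5 and C11 set, C9=C10 alkene) | OC(=O)[C@@]1(CCC(=O)OC)O[C@@H](COCc2ccc(OC)cc2)[C@@H](O[Si](C)(C)C(C)(C)C)C=C[C@H]1C(C)(C)C(=O)OC
A4 | alternative 2 | methyl (E)-4-{6-[(tert-butyldimethylsilyl)oxy]-3-(3-methoxy-3-oxopropyl)-5-{[(4-methoxybenzyl)oxy]methyl}-2-oxo-1,4-dioxepan-7-yl}-2,2-dimethylbut-3-enoate (C3 of the lactone is planarised on enolisation) | O=C1O[C@@H](/C=C/C(C)(C)C(=O)OC)[C@H](O[Si](C)(C)C(C)(C)C)[C@H](COCc2ccc(OC)cc2)OC1CCC(=O)OC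
A5 | alternative 3 | (5aS,7S,9aS)-3,7-dibromo-2-methoxy-2-{[(4-methoxybenzyl)oxy]methyl}-6,6,9a-trimethyl-2,5,5a,6,7,8,9,9a-octahydro-1-benzoxepine (ketal drawn as one epimer) | CC1(C)[C@@H](Br)CC[C@]2(C)O[C@@](OC)(COCc3ccc(OC)cc3)C(Br)=CC[C@@H]12
A6 | alternative 3 | (4aS,6S,8aS)-6-bromo-2-{[(4-methoxybenzyl)oxy]methyl}-5,5,8a-trimethyl-4a,5,6,7,8,8a-hexahydro-4H-chromene | CC1(C)[C@@H](Br)CC[C@]2(C)OC(COCc3ccc(OC)cc3)=CC[C@@H]12
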